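Numbering used below: C1 (CH–OAc), C2 (CH–OH), C3 (C(OH)Me), C4 (quaternary, side chain C11–C16), C5 (ring-fusion CH), C6, C7, C8=C9(Me), C10 (ring-fusion C–Me); ring A = C1–C5 + C10, ring B = C5–C10.
Retrosynthesis: cut C12–C13 (Stille), take C11 back to CH2OBn and C1 and C7 back to ketones; then cut ring A at C2–C3 (aldol) and ring B at C5–C10 (vinylogous Michael/6π closure) in one retro-step to open-chain triketone 14; cut 14 at C7–C8 into iodoalkene 6 and enal 12.
Enabling feature: O-bearing C1 lies between quaternary C10, whose C8=C9 alkene is β,γ to C1, and oxygenated C2, which is 1,2 to the C3 carbinol. As a ketone, C1 lets C10 react as the carbon end of an extended enolate and C2 as an aldol donor; a temporary C7 ketone makes C5 electrophilic and C10–H doubly activated.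
Forward: fragments joined at C7–C8; ring B (C5–C10) then ring A (C2–C3) in one base-mediated operation; C1 reduction/acetylation; removal of the C7 oxygen; butenolide attached last.
Stereochemistry: C4 from ethyl (S)-3-hydroxybutanoate by two Frater–Seebach alkylations (its carbinol is a relay, later oxidized); C5, C10, C2, C3 relayed from C4 in the cascade; C1 by reduction directed by the C3–OH.

Key step: step 10

Remark: compounds 4–6 and 13 are carried as diastereomer mixtures at carbons whose configuration is erased in steps 9 and 10; α/β refer to the faces of the decalin, β being the face of the C10 methyl.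

Step 1
Reactants: 1 but-3-yn-2-ol (racemic)
Product: 2 but-3-yn-2-yl methanesulfonate
Conditions: MsCl, Et3N, CH2Cl2, 0 °C
Reagents that add atoms: methanesulfonyl chloride, CS(=O)(=O)Cl
Why: Standard sulfonylation of a secondary propargylic alcohol, which makes it a substrate for the Marshall propargylation.

Step 2
Reactants: 2 but-3-yn-2-yl methanesulfonate; 3 (benzyloxy)acetaldehyde
Product: 4 1-(benzyloxy)-3-methylpent-4-yn-2-ol
Conditions: Pd(dppf)Cl2 (5 mol %), InI (1.3 equiv), THF/HMPA 3:1, rt
Reagents that add atoms: none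
Why: Marshall propargylation: zerovalent palladium ionizes the mesylate, InI gives an allenylindium that adds to the aldehyde in SE2′ fashion to give the homopropargylic alcohol (diastereomer ratio irrelevant here).

Step 3
Reactants: 4 1-(benzyloxy)-3-methylpent-4-yn-2-ol
Product: 6 (E)-1-(benzyloxy)-5-iodo-3,4-dimethylpent-4-en-2-ol, via alkenylalane 5 (not isolated)
Conditions: Me3Al (3 equiv), Cp2ZrCl2 (0.25 equiv), CH2Cl2, 0 °C → rt; then I2, THF, −30 °C
Reagents that add atoms: trimethylaluminium, C[Al](C)C; iodine, II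
Why: Negishi carboalumination is a syn addition that puts methyl on the internal carbon, and iodinolysis of the C–Al bond with retention should give the (E)-iodoalkene (C8, C9 with its methyl).

Step 4
Reactants: 7 ethyl (S)-3-hydroxybutanoate
Product: 8 ethyl (2S,3S)-3-hydroxy-2-methylbutanoate
Conditions: LiN(i-Pr)2 (2.2 equiv), THF, −78 → −20 °C; MeI, −78 → 0 °C
Reagents that add atoms: iodomethane, CI
Why: Frater–Seebach alkylation: the chelated dianion is methylated anti to the C3 methyl, giving the 2,3-anti ester.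

Step 5
Reactants: 8 ethyl (2S,3S)-3-hydroxy-2-methylbutanoate
Product: 9 ethyl (2S,3S)-2-[(benzyloxy)methyl]-3-hydroxy-2-methylbutanoate
Conditions: LiN(i-Pr)2 (2.2 equiv), THF/DMPU, −78 → −20 °C; BnOCH2Cl, −78 °C
Reagents that add atoms: benzyl chloromethyl ether, ClCOCc1ccccc1
Why: Second Frater–Seebach alkylation: the electrophile again enters anti to the carbinol methyl, so the quaternary carbon (future C4) should form as one diastereomer with CH2OBn (future C11) and the ester (future C5) correctly placed.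

Step 6
Reactants: 9 ethyl (2S,3S)-2-[(benzyloxy)methyl]-3-hydroxy-2-methylbutanoate
Product: 10 (2S,3S)-2-[(benzyloxy)methyl]-2-methylbutane-1,3-diol
Conditions: LiAlH4, THF, 0 °C → rt
Reagents that add atoms: none
Why: Hydride reduction of the ester to the primary alcohol (future C5); no stereocenter is touched.

Step 7
Reactants: 10 (2S,3S)-2-[(benzyloxy)methyl]-2-methylbutane-1,3-diol
Product: 12 (2E,4S,5S)-4-[(benzyloxy)methyl]-5-hydroxy-4-methylhex-2-enal, via aldehyde 11 (not isolated)
Conditions: TEMPO (10 mol %), PhI(OAc)2, CH2Cl2, rt; then Ph3P=CHCHO, 40 °C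
Reagents that add atoms: (triphenylphosphoranylidene)acetaldehyde, O=CC=P(c1ccccc1)(c1ccccc1)c1ccccc1
Why: Oxoammonium oxidation selects the primary over the secondary hydroxyl, and the stabilized ylide turns the non-enolizable aldehyde into the (E)-enal (Wittig reaction; C5=C6, C7).

Step 8
Reactants: 6 (E)-1-(benzyloxy)-5-iodo-3,4-dimethylpent-4-en-2-ol; 12 (2E,4S,5S)-4-[(benzyloxy)methyl]-5-hydroxy-4-methylhex-2-enal
Product: 13 (4E,7E,9S,10S)-1-(benzyloxy)-9-[(benzyloxy)methyl]-3,4,9-trimethylundeca-4,7-diene-2,6,10-triol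
Conditions: CrCl2 (4 equiv), NiCl2 (1 mol %), DMSO/THF, rt
Reagents that add atoms: none
Why: Nozaki–Hiyama–Kishi coupling: the alkenylchromium formed from 6 with retention adds 1,2 to the enal and tolerates the free hydroxyls; the new C7 carbinol configuration is irrelevant.

Step 9
Reactants: 13 (4E,7E,9S,10S)-1-(benzyloxy)-9-[(benzyloxy)methyl]-3,4,9-trimethylundeca-4,7-diene-2,6,10-triol
Product: 14 (4E,7E,9S)-1-(benzyloxy)-9-[(benzyloxy)methyl]-3,4,9-trimethylundeca-4,7-diene-2,6,10-trione
Conditions: Dess–Martin periodinane (4 equiv), pyridine, CH2Cl2, 0 °C → rt; used crude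
Reagents that add atoms: none
Why: Dess–Martin oxidation of the two secondary carbinols and the doubly allylic carbinol gives the triketone (C1, C3, C7) and leaves C4 as the only fixed stereocenter.

Step 10
Reactants: 14 (4E,7E,9S)-1-(benzyloxy)-9-[(benzyloxy)methyl]-3,4,9-trimethylundeca-4,7-diene-2,6,10-trione
Product: 16 trans-decal-8-ene-1,7-dione bearing 2α-OBn; 3α-OH; 3β-CH3; 4β-CH3; 4α-CH2OBn; 5α-H; 9-CH3; 10β-CH3, via ring B enone 15 (not isolated)
Conditions: KOt-Bu (1.1 equiv), THF/t-BuOH 10:1, −20 °C → rt; AcOH quench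
Reagents that add atoms: none
Why: Proposed new method: KOt-Bu removes the C10–H of 14, which is α to the C1 ketone and vinylogously α to the C7 ketone, and the delocalized trienolate (C8=C9 geometry equilibrates through its C8/C10 tautomers) closes ring B by C10→C5 attack on the (E)-C5=C6–C7=O enone, a 6-endo-trig vinylogous Michael addition equivalent to an oxyanion-accelerated disrotatory 6π-electrocyclization of C10=C9–C8=C7(O−)–C6=C5; the C1 ketone of 15, now enolizable only toward C2, then closes ring A by a 6-(enolendo)-exo-trig aldol addition onto the C3 methyl ketone. The closest known reaction types are charge-accelerated 6π-electrocyclizations of trienolates and the Michael–aldol α,α′-annulation of ketones; new is their use in one operation on an open-chain triketone with a vinylogous β-diketone carbon as the first nucleophile. Ring fusion (C5, C10): the C1 acyl group of the trienolate should lie cis to C8–H, because the other planar geometry suffers A(1,3) strain with the C9 methyl, and C4 is outside on the (E)-enone, so disrotation puts the C10 methyl and C4 cis on ring B, that is C5–H trans to the C10 methyl. C5 relative to C4: the new bond should form anti to the largest C4 substituent (CH2OBn) with the C4 methyl in the crowded position gauche to C6 and C10, which leaves the acetyl group gauche to C10 as ring A requires. C2 and C3: a chair transition state on the trans-fused ring B template, with potassium bridging the (Z)-α-benzyloxy enolate and ketone oxygens, places OBn equatorial at C2 (also the thermodynamic epimer) and OH axial/CH3 equatorial at C3. The step needs C10 to attack C5 faster than the C2 enolate attacks C7 (aldol aromatization) or the C3 methyl enolate attacks C1 or C7; the roughly 6 pKa units by which C10–H is more acidic, the loss of electrophilicity at C7 once it is part of the anion, and the reversibility of the ketone aldols should secure this.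

Step 11
Reactants: 16 trans-decal-8-ene-1,7-dione (2α-OBn; 3α-OH)
Product: 17 1β,3α-dihydroxy-trans-decal-8-en-7-one bearing 2α-OBn; 4α-CH2OBn; 3β,4β,9,10β-tetramethyl; 5α-H
Conditions: Me4NBH(OAc)3, MeCN/AcOH 1:1, −30 °C
Reagents that add atoms: none
Why: Evans–Saksena reduction: the axial C3 hydroxyl exchanges onto boron and delivers hydride to the α face of the C1 ketone, giving the 1,3-anti diol (equatorial 1β-OH) and leaving the C7 enone untouched.

Step 12
Reactants: 17 1β,3α-dihydroxy-trans-decal-8-en-7-one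
Product: 18 1β-acetoxy-3α-hydroxy-trans-decal-8-en-7-one bearing 2α-OBn; 4α-CH2OBn; 3β,4β,9,10β-tetramethyl; 5α-H
Conditions: Ac2O, pyridine, DMAP (cat.), CH2Cl2, rt
Reagents that add atoms: acetic anhydride, CC(=O)OC(C)=O
Why: DMAP-catalysed acetylation takes the secondary C1 hydroxyl; the tertiary C3 hydroxyl should not be acylated under these conditions.

Step 13
Reactants: 18 1β-acetoxy-3α-hydroxy-trans-decal-8-en-7-one
Product: 19 7,7-(ethane-1,2-diyldisulfanediyl) dithioketal of 18
Conditions: HS(CH2)2SH, BF3·OEt2 (cat.), CH2Cl2, −20 → 0 °C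
Reagents that add atoms: ethane-1,2-dithiol, SCCS
Why: Lewis-acid-catalysed dithioketalization of the only remaining ketone (C7); the C8=C9 alkene cannot move further into the ring past quaternary C10.

Step 14
Reactants: 19 C7 dithiolane
Product: 20 1β-acetoxy-2α-(benzyloxy)-4α-[(benzyloxy)methyl]-3α-hydroxy-3β,4β,9,10β-tetramethyl-5αH-trans-decal-8-ene
Conditions: Raney Ni (W-2), EtOH/acetone, rt → 50 °C
Reagents that add atoms: none
Why: Mozingo reduction: hydrogenolysis of both C–S bonds turns C7 into CH2 and so removes the activating oxygen; any loss of benzyl ether here would be harmless.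

Step 15
Reactants: 20 bis-benzyl ether
Product: 21 1β-acetoxy-4α-(hydroxymethyl)-3β,4β,9,10β-tetramethyl-5αH-trans-decal-8-ene-2α,3α-diol
Conditions: H2 (1 atm), Pd/C (10 %), EtOAc, rt
Reagents that add atoms: none
Why: Hydrogenolysis of both benzyl ethers; the trisubstituted C8=C9 alkene next to quaternary C10 should be too hindered to be hydrogenated.

Step 16
Reactants: 21 triol
Product: 22 C11 aldehyde: 1β-acetoxy-2α,3α-dihydroxy-3β,4β,9,10β-tetramethyl-5αH-trans-decal-8-ene-4α-carbaldehyde
Conditions: TEMPO (10 mol %), PhI(OAc)2, CH2Cl2, rt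
Reagents that add atoms: none
Why: Oxoammonium oxidation selects the primary neopentyl alcohol over the secondary and tertiary hydroxyls; a lactol with the 2α-OH would need a bridged bicyclo[2.2.1] acetal across the chair and is not expected.

Step 17
Reactants: 22 C11 aldehyde
Product: 23 4α-[(E)-2-iodoethenyl] compound: 1β-acetoxy-4α-[(E)-2-iodoethenyl]-3β,4β,9,10β-tetramethyl-5αH-trans-decal-8-ene-2α,3α-diol
Conditions: CrCl2 (6 equiv), CHI3 (2 equiv), THF/1,4-dioxane, 0 °C → rt
Reagents that add atoms: iodoform, IC(I)I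
Why: Takai olefination gives the (E)-iodoalkene (C11=C12) under non-basic conditions that leave the acetate next to the free 2-OH in place.

Step 18
Reactants: 24 4-bromofuran-2(5H)-one
Product: 25 4-(tributylstannyl)furan-2(5H)-one
Conditions: (Bu3Sn)2, Pd(PPh3)4 (5 mol %), toluene, 100 °C
Reagents that add atoms: hexabutyldistannane, CCCC[Sn](CCCC)(CCCC)[Sn](CCCC)(CCCC)CCCC
Why: Palladium-catalysed stannylation of the vinylogous acyl bromide with the distannane.

Step 19
Reactants: 23 (E)-iodoalkene; 25 4-(tributylstannyl)furan-2(5H)-one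
Product: 26 (1R,2S,3R,4R,4aS,8aR)-2,3-dihydroxy-3,4,8,8a-tetramethyl-4-[(E)-2-(5-oxo-2,5-dihydrofuran-3-yl)ethenyl]-1,2,3,4,4a,5,6,8a-octahydronaphthalen-1-yl acetate
Conditions: Pd2(dba)3 (5 mol %), AsPh3, CuI (cat.), DMF, rt → 40 °C
Reagents that add atoms: none
Why: Stille coupling joins C12 to C13 with retention of the (E)-alkene under neutral conditions, so no acetyl migration to the 2-OH is expected.

Compound list
1 | but-3-yn-2-ol (racemic) | CC(O)C#C | starting material
2 | but-3-yn-2-yl methanesulfonate | CC(OS(C)(=O)=O)C#C | intermediate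
3 | (benzyloxy)acetaldehyde | O=CCOCc1ccccc1 | starting material
4 | 1-(benzyloxy)-3-methylpent-4-yn-2-ol (diastereomer mixture) | C#CC(C)C(O)COCc1ccccc1 | intermediate
5 | alkenylalane: dimethylaluminium alkoxide of (E)-1-(benzyloxy)-5-(dimethylalumanyl)-3,4-dimethylpent-4-en-2-ol | C[Al](C)/C=C(C)/C(C)C(COCc1ccccc1)O[Al](C)C | intermediate
6 | (E)-1-(benzyloxy)-5-iodo-3,4-dimethylpent-4-en-2-ol (diastereomer mixture) | I/C=C(C)/C(C)C(O)COCc1ccccc1 | intermediate
7 | ethyl (S)-3-hydroxybutanoate | C[C@H](O)CC(=O)OCC | starting material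
8 | ethyl (2S,3S)-3-hydroxy-2-methylbutanoate | C[C@H](O)[C@H](C)C(=O)OCC | intermediate
9 | ethyl (2S,3S)-2-[(benzyloxy)methyl]-3-hydroxy-2-methylbutanoate | C[C@H](O)[C@](C)(COCc1ccccc1)C(=O)OCC | intermediate
10 | (2S,3S)-2-[(benzyloxy)methyl]-2-methylbutane-1,3-diol | C[C@H](O)[C@](C)(COCc1ccccc1)CO | intermediate
11 | (2S,3S)-2-[(benzyloxy)methyl]-3-hydroxy-2-methylbutanal | C[C@H](O)[C@](C)(COCc1ccccc1)C=O | intermediate
12 | (2E,4S,5S)-4-[(benzyloxy)methyl]-5-hydroxy-4-methylhex-2-enal | C[C@H](O)[C@](C)(COCc1ccccc1)/C=C/C=O | intermediate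
13 | (4E,7E,9S,10S)-1-(benzyloxy)-9-[(benzyloxy)methyl]-3,4,9-trimethylundeca-4,7-diene-2,6,10-triol (mixture at C2, C3, C6) | C[C@H](O)[C@](C)(COCc1ccccc1)/C=C/C(O)/C=C(\C)C(C)C(O)COCc1ccccc1 | intermediate
14 | (4E,7E,9S)-1-(benzyloxy)-9-[(benzyloxy)methyl]-3,4,9-trimethylundeca-4,7-diene-2,6,10-trione | CC(=O)[C@](C)(COCc1ccccc1)/C=C/C(=O)/C=C(\C)C(C)C(=O)COCc1ccccc1 | intermediate
15 | (4R,5S)-4-[(benzyloxy)acetyl]-5-[(2S)-1-(benzyloxy)-2-methyl-3-oxobutan-2-yl]-3,4-dimethylcyclohex-2-en-1-one | CC(=O)[C@](C)(COCc1ccccc1)[C@H]1CC(=O)C=C(C)[C@]1(C)C(=O)COCc1ccccc1 | intermediate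
16 | 2α-(benzyloxy)-4α-[(benzyloxy)methyl]-3α-hydroxy-3β,4β,9,10β-tetramethyl-5αH-trans-decal-8-ene-1,7-dione | O=C1[C@H](OCc2ccccc2)[C@](C)(O)[C@](C)(COCc2ccccc2)[C@H]2CC(=O)C=C(C)[C@]12C | intermediate
17 | 2α-(benzyloxy)-4α-[(benzyloxy)methyl]-1β,3α-dihydroxy-3β,4β,9,10β-tetramethyl-5αH-trans-decal-8-en-7-one | O[C@H]1[C@H](OCc2ccccc2)[C@](C)(O)[C@](C)(COCc2ccccc2)[C@H]2CC(=O)C=C(C)[C@]12C | intermediate
18 | 1β-acetoxy-2α-(benzyloxy)-4α-[(benzyloxy)methyl]-3α-hydroxy-3β,4β,9,10β-tetramethyl-5αH-trans-decal-8-en-7-one | CC(=O)O[C@H]1[C@H](OCc2ccccc2)[C@](C)(O)[C@](C)(COCc2ccccc2)[C@H]2CC(=O)C=C(C)[C@]12C | intermediate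
19 | C7 1,3-dithiolane of 18 | CC(=O)O[C@H]1[C@H](OCc2ccccc2)[C@](C)(O)[C@](C)(COCc2ccccc2)[C@H]2CC3(SCCS3)C=C(C)[C@]12C | intermediate
20 | 1β-acetoxy-2α-(benzyloxy)-4α-[(benzyloxy)methyl]-3α-hydroxy-3β,4β,9,10β-tetramethyl-5αH-trans-decal-8-ene | CC(=O)O[C@H]1[C@H](OCc2ccccc2)[C@](C)(O)[C@](C)(COCc2ccccc2)[C@H]2CCC=C(C)[C@]12C | intermediate
21 | 1β-acetoxy-4α-(hydroxymethyl)-3β,4β,9,10β-tetramethyl-5αH-trans-decal-8-ene-2α,3α-diol | CC(=O)O[C@H]1[C@H](O)[C@](C)(O)[C@](C)(CO)[C@H]2CCC=C(C)[C@]12C | intermediate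
22 | 1β-acetoxy-2α,3α-dihydroxy-3β,4β,9,10β-tetramethyl-5αH-trans-decal-8-ene-4α-carbaldehyde | CC(=O)O[C@H]1[C@H](O)[C@](C)(O)[C@](C)(C=O)[C@H]2CCC=C(C)[C@]12C | intermediate
23 | 1β-acetoxy-4α-[(E)-2-iodoethenyl]-3β,4β,9,10β-tetramethyl-5αH-trans-decal-8-ene-2α,3α-diol | CC(=O)O[C@H]1[C@H](O)[C@](C)(O)[C@](C)(/C=C/I)[C@H]2CCC=C(C)[C@]12C | intermediate
24 | 4-bromofuran-2(5H)-one | BrC1=CC(=O)OC1 | starting material
25 | 4-(tributylstannyl)furan-2(5H)-one | CCCC[Sn](CCCC)(CCCC)C1=CC(=O)OC1 | intermediate
26 | (1R,2S,3R,4R,4aS,8aR)-2,3-dihydroxy-3,4,8,8a-tetramethyl-4-[(E)-2-(5-oxo-2,5-dihydrofuran-3-yl)ethenyl]-1,2,3,4,4a,5,6,8a-octahydronaphthalen-1-yl acetate | CC(=O)O[C@H]1[C@H](O)[C@](C)(O)[C@](C)(/C=C/C2=CC(=O)OC2)[C@H]2CCC=C(C)[C@]12C | target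

Total step count: 19. Longest linear sequence: 15 steps (steps 4–17 and 19, from ethyl (S)-3-hydroxybutanoate).

Steps most likely to fail

1. Step 10 (Proposed new method). What may go wrong: aldol attack of the C2 enolate on C7 followed by aromatization to a phenol; ring closure from the trienolate geometry with the C1 acyl group outside, giving the cis ring fusion; weak facial discrimination by C4; aldol through the C3 methyl enolate. Fallback with known reactions, closing ring B before C1 is a ketone: setting out from 13, MnO2 (CH2Cl2, rt) should oxidize only the doubly allylic C7 carbinol to dienone diol F1. Excess TESOTf/Et3N silylates both hydroxyls and enolizes the dienone at C10 to the 3-silyloxyhexatriene F2. Heating (toluene, 110 °C) effects a thermal disrotatory 6π-electrocyclization to cyclohexadiene F3, and HF·pyridine gives enone diol F4. Dess–Martin oxidation gives 15, and a separate aldol cyclization (LiN(SiMe3)2, THF, −78 °C) comes back to the route at 16.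

2. Step 5. What may go wrong: O-alkylation of the alkoxide, incomplete alkylation of the tetrasubstituted enolate, erosion of facial selectivity. Fallback: setting out from 8, the same dianion is intercepted with monomeric formaldehyde (aldol addition instead of alkylation) to give diol ester F5. Its primary hydroxyl is benzylated selectively through the stannylene acetal (Bu2SnO; BnBr, CsF), coming back at 9.

3. Step 14. What may go wrong: partial saturation or migration of the C8=C9 alkene, incomplete C–S hydrogenolysis. Fallback: setting out from 18 (no dithiolane), Luche reduction (NaBH4, CeCl3, MeOH, −40 °C) gives allylic alcohol F6. Ionic hydrogenolysis (Et3SiH, BF3·OEt2, CH2Cl2, −78 °C; hydride at the less hindered C7 end of the allyl cation, the deactivated tertiary C3–OH staying) comes back at 20.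

Further compounds
F1 | step 10 | (4E,7E,9S,10S)-1-(benzyloxy)-9-[(benzyloxy)methyl]-2,10-dihydroxy-3,4,9-trimethylundeca-4,7-dien-6-one | C[C@H](O)[C@](C)(COCc1ccccc1)/C=C/C(=O)/C=C(\C)C(C)C(O)COCc1ccccc1
F2 | step 10 | (7E,9S,10S)-1-(benzyloxy)-9-[(benzyloxy)methyl]-3,4,9-trimethyl-2,6,10-tris(triethylsilyloxy)undeca-3,5,7-triene | C[C@H](O[Si](CC)(CC)CC)[C@](C)(COCc1ccccc1)/C=C/C(O[Si](CC)(CC)CC)=CC(C)=C(C)C(O[Si](CC)(CC)CC)COCc1ccccc1
F3 | step 10 | ring B cyclohexa-1,3-diene silyl enol ether (C5–C10 closed; three OTES groups at C1, C3, C7) | C[C@H](O[Si](CC)(CC)CC)[C@](C)(COCc1ccccc1)[C@H]1C=C(O[Si](CC)(CC)CC)C=C(C)[C@]1(C)C(O[Si](CC)(CC)CC)COCc1ccccc1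
F4 | step 10 | 4-[2-(benzyloxy)-1-hydroxyethyl]-5-[(2S,3S)-1-(benzyloxy)-3-hydroxy-2-methylbutan-2-yl]-3,4-dimethylcyclohex-2-en-1-one | C[C@H](O)[C@](C)(COCc1ccccc1)[C@H]1CC(=O)C=C(C)[C@]1(C)C(O)COCc1ccccc1
F5 | step 5 | ethyl (2S,3S)-3-hydroxy-2-(hydroxymethyl)-2-methylbutanoate | C[C@H](O)[C@](C)(CO)C(=O)OCC
F6 | step 14 | 7-hydroxy analogue of 18 (allylic alcohol, C7 epimers) | CC(=O)O[C@H]1[C@H](OCc2ccccc2)[C@](C)(O)[C@](C)(COCc2ccccc2)[C@H]2CC(O)C=C(C)[C@]12C
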